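**Plan**

1. Numbering follows the labdanes: ring A = C1–C5 and C10, ring B = C5–C10, chain C11–C15 on C9, butenolide on C15. The retrosynthesis cuts C12–C13 (fragment union), then the carbinol–butenolide bond in the side-chain fragment, then the two ring A bonds C1–C10 and C4–C5.
2. The enabling feature is the C6 oxygen next to the ring-fusion carbon C5. As a ketone it makes C5=C10 of ring B (C10 carrying the angular methyl) an enone whose two carbons are the fusion atoms, so ring A (C1–C4, gem-dimethyl C4) can be added as a 2-silyloxy diene in one Diels–Alder event that creates both quaternary carbons C4 and C10.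
3. Forward: ring B is not closed but taken from an arene (Heck, all-cis hydrogenation, oxidation, desymmetrizing enolisation, Saegusa–Ito). Ring A closes in step 7 and no ring of the target is formed afterwards. The C2 silyloxy helper leaves via enol triflate hydrogenolysis. The C6 ketone then serves to install the C8 carbinol (C7=C8 enone, 7α,8α-epoxide, reductive opening) before it is reduced.
4. Stereochemistry: the absolute configuration comes from a chiral lithium amide desymmetrization of a meso ketone. It is relayed to C10 by the face selectivity of the Diels–Alder step (anti to the cis C9 chain and C8 methyl). C5 and C9 are set by equilibration to the trans-decalin, C8 by α-face epoxidation (β face blocked by the C10 methyl), and C6 by thermodynamic dissolving-metal reduction.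
5. Side chain: the syn (S,S) carbinol/butenolide pair comes from a BINOL–titanium vinylogous Mukaiyama aldol on (E)-3-iodobut-2-enal with a silyloxyfuran made from commercial 4-methylfuran-2(5H)-one. The E alkene comes from syn-hydrozirconation and a stereoretentive nickel-electrocatalytic decarboxylative alkenylation that joins C12 to C13.

Key step: step 7

Remark: the (S,S)-lithium amide (step 4) and (R)-BINOL (step 15) are assigned by analogy with the closest cases; should either sense of induction be opposite, the enantiomeric base or ligand is used without other change.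

**Step 1**
Reactants: 1 4-bromo-3,5-dimethylphenol; 2 methyl acrylate
Product: 3 methyl (E)-3-(4-hydroxy-2,6-dimethylphenyl)prop-2-enoate
Conditions: Pd(OAc)2 (2 mol %), P(o-tol)3, NaOAc, DMAc, 130 °C
Reagents that add atoms: none
Why: Mizoroki–Heck coupling of a 2,6-dimethylaryl bromide with an acrylate is established for this hindered pattern, tolerates the free phenol and gives the E cinnamate by syn β-hydride elimination.

**Step 2**
Reactants: 3 methyl (E)-3-(4-hydroxy-2,6-dimethylphenyl)prop-2-enoate
Product: 4 methyl 3-[(1s,2R,4r,6S)-4-hydroxy-2,6-dimethylcyclohexyl]propanoate (all-cis)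
Conditions: H2 (60 bar), 5 % Rh/Al2O3, MeOH, 50 °C
Reagents that add atoms: none
Why: Heterogeneous arene hydrogenation on rhodium delivers all ring hydrogens from the catalyst face, so the two methyls and the side chain should end up mutually cis while the alkene is saturated as well; the carbinol configuration is irrelevant.

**Step 3**
Reactants: 4 methyl 3-[(1s,2R,4r,6S)-4-hydroxy-2,6-dimethylcyclohexyl]propanoate
Product: 5 methyl 3-[(1s,2R,6S)-2,6-dimethyl-4-oxocyclohexyl]propanoate (all-cis, meso)
Conditions: TEMPO (cat.), KBr (cat.), NaOCl, NaHCO3, CH2Cl2/H2O, 0 °C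
Reagents that add atoms: none
Why: Oxoammonium (TEMPO/hypochlorite) oxidation of the secondary alcohol gives the meso ketone without touching the ester or the β-stereocentres.

**Step 4**
Reactants: 5 methyl 3-[(1s,2R,6S)-2,6-dimethyl-4-oxocyclohexyl]propanoate
Product: 6 methyl 3-[(1S,2S,6S)-2,6-dimethyl-4-(trimethylsilyloxy)cyclohex-3-en-1-yl]propanoate
Conditions: (S,S)-bis(1-phenylethyl)amine, n-BuLi, LiCl, THF, −78 °C; then TMSCl, 5, −100 °C
Reagents that add atoms: chlorotrimethylsilane (C[Si](C)(C)Cl)
Why: Enantioselective deprotonation of a meso cyclohexanone by a chiral lithium amide with in situ silylation distinguishes the two enantiotopic α-methylene groups, which turns the existing cis ring centres into the source of absolute configuration; the ketone α-protons react in preference to those of the ester.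

**Step 5**
Reactants: 6 methyl 3-[(1S,2S,6S)-2,6-dimethyl-4-(trimethylsilyloxy)cyclohex-3-en-1-yl]propanoate
Product: 7 methyl 3-[(1S,6S)-2,6-dimethyl-4-oxocyclohex-2-en-1-yl]propanoate (side chain and 6-methyl cis)
Conditions: Pd(OAc)2 (1.05 equiv), MeCN, rt
Reagents that add atoms: none
Why: Saegusa–Ito oxidation: the palladium enolate formed from the enol silane can only undergo β-hydride elimination toward the methyl-bearing carbon, giving the β-methyl enone (C5=C10) while the C9 and C8 centres stay untouched.

**Step 6**
Reactants: 8 mesityl oxide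
Product: 9 tert-butyldimethyl[(4-methylpenta-1,3-dien-2-yl)oxy]silane
Conditions: LDA, THF, −78 °C; TBSCl, DMPU, −78 °C → rt
Reagents that add atoms: tert-butyldimethylsilyl chloride (CC(C)(C)[Si](C)(C)Cl)
Why: Kinetic deprotonation at the acetyl methyl group and O-silylation give the cross-conjugated 2-silyloxy diene (silyl enol ether formation).

**Step 7**
Reactants: 7 methyl 3-[(1S,6S)-2,6-dimethyl-4-oxocyclohex-2-en-1-yl]propanoate; 9 tert-butyldimethyl[(4-methylpenta-1,3-dien-2-yl)oxy]silane
Product: 10 methyl 3-[(1S,2S,4aR,8aR)-7-(tert-butyldimethylsilyloxy)-2,5,5,8a-tetramethyl-4-oxo-1,2,3,4,4a,5,8,8a-octahydronaphthalen-1-yl]propanoate (cis-fused)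
Conditions: Tf2NH (10 mol %), 9 (2.5 equiv), CH2Cl2, −78 → −20 °C; Et3N quench
Reagents that add atoms: none
Why: The silyl triflimide generated from Tf2NH and a little diene activates the C6 carbonyl of 7; the nucleophilic CH2 terminus of the diene (future C1) attacks the enone β-carbon C10 and the resulting enol silane carbon C5 closes onto the gem-dimethyl terminus (future C4), a Diels–Alder reaction that is highly asynchronous or a stepwise double Mukaiyama–Michael addition. The closest known reaction type is the strong-acid-promoted (triflimide or mixed AlBr3/AlMe3) Diels–Alder reaction of 4-methyl-2-silyloxypenta-1,3-diene and related hindered silyloxy dienes with α- or β-substituted cyclohexenones, which builds quaternary ring-fusion carbons. Ring A is closed as a six-membered carbocycle by [4+2] union, the second bond (C4–C5) being a 6-(enolexo)-endo-trig Michael closure if the process is stepwise. C10 is set by approach of the diene to the face of ring B anti to the cis C9 chain and C8 methyl (axial attack on the half-chair whose C9 chain is pseudoaxial, which also relieves allylic strain with the C10 methyl); C5 forms cis to the new C1–C10 bond and is corrected in step 11 because it is epimerizable next to C6=O; C4 is not stereogenic. The step needs regioselectivity (C1 to C10, C4 to C5), which follows from the polarisation of both partners, face selectivity, secured by the two β-face substituents, and chemoselectivity over the ester, which is a weaker Lewis base and no dienophile.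

**Step 8**
Reactants: 10 the Diels–Alder adduct (7-silyloxy octalone ester)
Product: 11 methyl 3-[(1S,2S,4aR,8aR)-2,5,5,8a-tetramethyl-4-oxo-7-(trifluoromethylsulfonyloxy)-1,2,3,4,4a,5,8,8a-octahydronaphthalen-1-yl]propanoate
Conditions: CsF, PhNTf2, DME, rt
Reagents that add atoms: N-phenylbis(trifluoromethanesulfonimide) (O=S(=O)(N(c1ccccc1)S(=O)(=O)C(F)(F)F)C(F)(F)F)
Why: Fluoride-induced desilylation of the enol silane and O-triflation of the caesium enolate convert the C2 helper oxygen regiospecifically into an enol triflate while the C6 ketone, which is never enolised by base here, stays differentiated.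

**Step 9**
Reactants: 11 the enol triflate
Product: 12 methyl 3-[(1S,2S,4aR,8aR)-2,5,5,8a-tetramethyl-4-oxodecahydronaphthalen-1-yl]propanoate (cis-fused)
Conditions: H2 (1 atm), PtO2 (cat.), EtOAc, rt
Reagents that add atoms: none
Why: Catalytic hydrogenolysis of an enol triflate over platinum removes the C2 oxygen and saturates C2=C3 in one operation without creating a stereocentre; the hindered C6 ketone should persist, and any over-reduced alcohol would be returned to the ketone by IBX in step 10.

**Step 10**
Reactants: 12 the cis-fused keto ester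
Product: 13 methyl 3-[(1S,4aR,8aR)-2,5,5,8a-tetramethyl-4-oxo-1,4,4a,5,6,7,8,8a-octahydronaphthalen-1-yl]propanoate (cis-fused C7=C8 enone)
Conditions: IBX (2.5 equiv), DMSO, 75 °C
Reagents that add atoms: none
Why: IBX dehydrogenation of a ketone through its enol can only introduce the C7=C8 double bond because C5 is flanked by the quaternary C4 and C10; the C8 centre that served to steer step 7 is erased on purpose.

**Step 11**
Reactants: 13 the cis-fused enone ester
Product: 15 3-[(1R,2S,3S,4aS,8aR)-2,3-epoxy-2,5,5,8a-tetramethyl-4-oxodecahydronaphthalen-1-yl]propanoic acid (7α,8α-epoxy-6-ketone, trans-fused), via trans-fused enone carboxylate 14 (not isolated)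
Conditions: LiOH, MeOH/H2O, 50 °C; then 30 % H2O2, 0 °C → rt; 1 M HCl to pH 4
Reagents that add atoms: lithium hydroxide ([Li+].[OH-]); hydrogen peroxide (OO)
Why: Hydroxide saponifies the ester and equilibrates C5 (through the cross-conjugated dienolate) and C9 (through the extended dienolate) to the more stable trans-decalin with equatorial chain, after which Weitz–Scheffer nucleophilic epoxidation should deliver the hydroperoxide to C8 from the α face because the β face is blocked by the 1,3-diaxial C10 methyl, setting C7 and C8.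

**Step 12**
Reactants: 15 the epoxy keto acid
Product: 17 3-[(1R,2R,4S,4aS,8aS)-2,4-dihydroxy-2,5,5,8a-tetramethyldecahydronaphthalen-1-yl]propanoic acid, via 8α-hydroxy 6-ketone 16 (not isolated)
Conditions: Li (excess), NH3(l)/THF, −78 °C; MeOH, −78 → −33 °C; NH4Cl
Reagents that add atoms: none
Why: Dissolving-metal reduction first cleaves the C7–O bond of the α,β-epoxy ketone (C8 keeps its α oxygen, the enolate protects C6) and, once methanol regenerates the ketone, reduces it under thermodynamic control to the equatorial 6α alcohol, the epimer that hydride attack from the open α face would not give; the carboxylate is inert.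

**Step 13**
Reactants: 18 4-methylfuran-2(5H)-one
Product: 19 trimethyl[(4-methylfuran-2-yl)oxy]silane
Conditions: TMSOTf, Et3N, Et2O, 0 °C
Reagents that add atoms: trimethylsilyl trifluoromethanesulfonate (C[Si](C)(C)OS(=O)(=O)C(F)(F)F)
Why: Soft enolisation of the butenolide at its γ-position and O-silylation give the aromatic 2-silyloxyfuran (silyl dienol ether formation); the lactone ring is carried over from the commercial material.

**Step 14**
Reactants: 20 1,1-diethoxybut-2-yne
Product: 23 (E)-3-iodobut-2-enal, via alkenylzirconocene chloride 21 (not isolated), via iodo acetal 22 (not isolated)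
Conditions: Cp2Zr(H)Cl, THF, rt; I2, 0 °C; 1 M HCl, THF, rt
Reagents that add atoms: iodine (II); water (O)
Why: Syn-hydrozirconation places zirconium on the methyl-bearing alkyne carbon (the less hindered terminus after equilibration), iodinolysis proceeds with retention to the E iodide, and mild acid unmasks the aldehyde.

**Step 15**
Reactants: 19 trimethyl[(4-methylfuran-2-yl)oxy]silane; 23 (E)-3-iodobut-2-enal
Product: 25 (5S)-5-[(1S,2E)-1-hydroxy-3-iodobut-2-en-1-yl]-4-methylfuran-2(5H)-one, via silyl ether 24 (not isolated)
Conditions: Ti(OiPr)4/(R)-BINOL (20 mol %), Et2O, −20 °C; 1 M HCl, THF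
Reagents that add atoms: none
Why: Catalytic asymmetric vinylogous Mukaiyama aldol reaction: the furan γ-carbon adds 1,2 to the enal, the syn (threo) relative topicity is the usual outcome of Lewis acid-promoted additions of 2-silyloxyfurans, and the chiral BINOL–titanium complex should select the aldehyde Re face to give the (1S) carbinol and with it the (5S) lactone centre.

**Step 16**
Reactants: 17 the dihydroxy acid; 25 the iodoalkenyl butenolide
Product: 27 (5S)-5-[(1S,2E)-5-[(1R,2R,4S,4aS,8aS)-2,4-dihydroxy-2,5,5,8a-tetramethyldecahydronaphthalen-1-yl]-1-hydroxy-3-methylpent-2-en-1-yl]-4-methylfuran-2(5H)-one (target), via redox-active ester 26 (not isolated)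
Conditions: N-hydroxyphthalimide, DIC, CH2Cl2, rt; then 25, NiCl2·6H2O (20 mol %), 2,2′-bipyridine, AgNO3 (0.3 equiv), DMF, Mg anode/RVC cathode, constant current, rt
Reagents that add atoms: none
Why: Nickel-electrocatalytic decarboxylative alkenylation: cathodic reduction fragments the N-acyloxyphthalimide to the primary C12 radical, which is captured by the alkenylnickel species from oxidative addition of the vinyl iodide, and reductive elimination forms C12–C13 with retention of the E geometry; free hydroxyls and the β,β-disubstituted butenolide are tolerated and no stereocentre is touched.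

**Compound list**

1 | 4-bromo-3,5-dimethylphenol | Cc1cc(O)cc(C)c1Br | starting material
2 | methyl acrylate | C=CC(=O)OC | starting material
3 | methyl (E)-3-(4-hydroxy-2,6-dimethylphenyl)prop-2-enoate | COC(=O)/C=C/c1c(C)cc(O)cc1C | intermediate
4 | methyl 3-[(1s,2R,4r,6S)-4-hydroxy-2,6-dimethylcyclohexyl]propanoate (all-cis) | COC(=O)CC[C@@H]1[C@H](C)C[C@H](O)C[C@@H]1C | intermediate
5 | methyl 3-[(1s,2R,6S)-2,6-dimethyl-4-oxocyclohexyl]propanoate (all-cis, meso) | COC(=O)CC[C@@H]1[C@H](C)CC(=O)C[C@@H]1C | intermediate
6 | methyl 3-[(1S,2S,6S)-2,6-dimethyl-4-(trimethylsilyloxy)cyclohex-3-en-1-yl]propanoate | COC(=O)CC[C@@H]1[C@H](C)C=C(O[Si](C)(C)C)C[C@@H]1C | intermediate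
7 | methyl 3-[(1S,6S)-2,6-dimethyl-4-oxocyclohex-2-en-1-yl]propanoate | COC(=O)CC[C@@H]1C(C)=CC(=O)C[C@@H]1C | intermediate
8 | mesityl oxide (4-methylpent-3-en-2-one) | CC(=O)C=C(C)C | starting material
9 | tert-butyldimethyl[(4-methylpenta-1,3-dien-2-yl)oxy]silane | C=C(O[Si](C)(C)C(C)(C)C)C=C(C)C | intermediate
10 | methyl 3-[(1S,2S,4aR,8aR)-7-(tert-butyldimethylsilyloxy)-2,5,5,8a-tetramethyl-4-oxo-1,2,3,4,4a,5,8,8a-octahydronaphthalen-1-yl]propanoate | COC(=O)CC[C@@H]1[C@@]2(C)CC(O[Si](C)(C)C(C)(C)C)=CC(C)(C)[C@H]2C(=O)C[C@@H]1C | intermediate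
11 | methyl 3-[(1S,2S,4aR,8aR)-2,5,5,8a-tetramethyl-4-oxo-7-(trifluoromethylsulfonyloxy)-1,2,3,4,4a,5,8,8a-octahydronaphthalen-1-yl]propanoate | COC(=O)CC[C@@H]1[C@@]2(C)CC(OS(=O)(=O)C(F)(F)F)=CC(C)(C)[C@H]2C(=O)C[C@@H]1C | intermediate
12 | methyl 3-[(1S,2S,4aR,8aR)-2,5,5,8a-tetramethyl-4-oxodecahydronaphthalen-1-yl]propanoate (cis-fused) | COC(=O)CC[C@@H]1[C@@]2(C)CCCC(C)(C)[C@H]2C(=O)C[C@@H]1C | intermediate
13 | methyl 3-[(1S,4aR,8aR)-2,5,5,8a-tetramethyl-4-oxo-1,4,4a,5,6,7,8,8a-octahydronaphthalen-1-yl]propanoate (cis-fused) | COC(=O)CC[C@@H]1[C@@]2(C)CCCC(C)(C)[C@H]2C(=O)C=C1C | intermediate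
14 | 3-[(1S,4aS,8aR)-2,5,5,8a-tetramethyl-4-oxo-1,4,4a,5,6,7,8,8a-octahydronaphthalen-1-yl]propanoic acid (trans-fused; present as lithium carboxylate) | OC(=O)CC[C@@H]1[C@@]2(C)CCCC(C)(C)[C@@H]2C(=O)C=C1C | intermediate (not isolated)
15 | 3-[(1R,2S,3S,4aS,8aR)-2,3-epoxy-2,5,5,8a-tetramethyl-4-oxodecahydronaphthalen-1-yl]propanoic acid (7α,8α-epoxide) | OC(=O)CC[C@@H]1[C@@]2(C)CCCC(C)(C)[C@@H]2C(=O)[C@H]3O[C@]31C | intermediate
16 | 3-[(1R,2R,4aS,8aR)-2-hydroxy-2,5,5,8a-tetramethyl-4-oxodecahydronaphthalen-1-yl]propanoic acid | OC(=O)CC[C@@H]1[C@@]2(C)CCCC(C)(C)[C@@H]2C(=O)C[C@@]1(C)O | intermediate (not isolated)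
17 | 3-[(1R,2R,4S,4aS,8aS)-2,4-dihydroxy-2,5,5,8a-tetramethyldecahydronaphthalen-1-yl]propanoic acid | OC(=O)CC[C@@H]1[C@@]2(C)CCCC(C)(C)[C@@H]2[C@@H](O)C[C@@]1(C)O | intermediate
18 | 4-methylfuran-2(5H)-one | CC1=CC(=O)OC1 | starting material
19 | trimethyl[(4-methylfuran-2-yl)oxy]silane | Cc1coc(O[Si](C)(C)C)c1 | intermediate
20 | 1,1-diethoxybut-2-yne | CC#CC(OCC)OCC | starting material
21 | chlorobis(cyclopentadienyl)[(E)-4,4-diethoxybut-2-en-2-yl]zirconium | CCOC(OCC)/C=C(\C)[Zr](Cl)(C1C=CC=C1)C1C=CC=C1 | intermediate (not isolated)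
22 | (E)-1,1-diethoxy-3-iodobut-2-ene | CCOC(OCC)/C=C(\C)I | intermediate (not isolated)
23 | (E)-3-iodobut-2-enal | O=C/C=C(\C)I | intermediate
24 | (5S)-5-[(1S,2E)-3-iodo-1-(trimethylsilyloxy)but-2-en-1-yl]-4-methylfuran-2(5H)-one | CC1=CC(=O)O[C@@H]1[C@@H](O[Si](C)(C)C)/C=C(\C)I | intermediate (not isolated)
25 | (5S)-5-[(1S,2E)-1-hydroxy-3-iodobut-2-en-1-yl]-4-methylfuran-2(5H)-one | CC1=CC(=O)O[C@@H]1[C@@H](O)/C=C(\C)I | intermediate
26 | 1,3-dioxoisoindolin-2-yl 3-[(1R,2R,4S,4aS,8aS)-2,4-dihydroxy-2,5,5,8a-tetramethyldecahydronaphthalen-1-yl]propanoate | O=C(CC[C@@H]1[C@@]2(C)CCCC(C)(C)[C@@H]2[C@@H](O)C[C@@]1(C)O)ON1C(=O)c2ccccc2C1=O | intermediate (not isolated)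
27 | (5S)-5-[(1S,2E)-5-[(1R,2R,4S,4aS,8aS)-2,4-dihydroxy-2,5,5,8a-tetramethyldecahydronaphthalen-1-yl]-1-hydroxy-3-methylpent-2-en-1-yl]-4-methylfuran-2(5H)-one | CC1=CC(=O)O[C@@H]1[C@@H](O)/C=C(\C)CC[C@@H]1[C@@]2(C)CCCC(C)(C)[C@@H]2[C@@H](O)C[C@@]1(C)O | target

**Step count and risks**

Total step count: 16. Longest linear sequence: 12 steps (steps 1–5, 7–12 and 16).

Most likely to fail, step 7: bond formation at the fully substituted β-carbon C10 may be slower than protodesilylation or oligomerisation of the diene, or the face selectivity may be too low. The fallback makes the two ring A bonds in separate, individually known operations and sets out from 7. Acid-catalysed addition of methanol to commercial 5-bromo-2-methylpent-2-ene would give 5-bromo-2-methoxy-2-methylpentane F1, which is converted with magnesium into (4-methoxy-4-methylpentyl)magnesium bromide F2. Conjugate addition of F2 to 7 (CuBr·SMe2 cat., TMSCl, THF, −78 °C), anti to the two β-face substituents, forms the C1–C10 bond and traps the enolate regiospecifically as the trimethylsilyl enol ether F3. TiCl4 in CH2Cl2 at −78 °C then ionises the tertiary methyl ether and the enol silane carbon C5 is alkylated intramolecularly by the tertiary cation at C4 (α-tert-alkylation of a silyl enol ether). This gives 12 directly, possibly together with its trans-fused C5 epimer F4, which converges with 12 at 14 in steps 10 and 11. The fallback comes back to the route at 12.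

Step 15: the simple diastereoselection (syn against anti) or the enantiofacial selectivity may be poor with a β-iodo enal, and addition–elimination at the iodo-bearing carbon may compete. The fallback gives up catalyst control and sets out from 19 and 23. BF3·OEt2 in CH2Cl2 at −78 °C promotes the syn-selective vinylogous aldol addition to give the racemate of 25 with its enantiomer (5R)-5-[(1R,2E)-1-hydroxy-3-iodobut-2-en-1-yl]-4-methylfuran-2(5H)-one F5. The racemate is resolved on this small, early fragment by preparative chromatography on a chiral stationary phase. The fallback comes back at 25.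

Step 16: the activated ester may lactonise onto the tertiary 8-hydroxyl, or reduction and dimerisation of the two partners may outrun the cross-coupling. The fallback builds the chain by carbonyl chemistry on the core and sets out from 17. Excess MeLi (THF, 0 °C) converts the carboxylate into the methyl ketone F6. Horner–Wadsworth–Emmons olefination with triethyl phosphonoacetate and NaH gives the ethyl (E)-enoate F7, from which any Z isomer is removed. i-Bu2AlH gives the allylic alcohol F8, and MnO2 oxidises only the allylic hydroxyl to the enal F9. The vinylogous Mukaiyama aldol reaction of F9 with 19 under the conditions of step 15, where the chiral titanium catalyst controls the two new centres, then arrives at 27.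

**Further compounds**

F1 | step 7 | 5-bromo-2-methoxy-2-methylpentane | COC(C)(C)CCCBr
F2 | step 7 | (4-methoxy-4-methylpentyl)magnesium bromide | COC(C)(C)CCC[Mg]Br
F3 | step 7 | methyl 3-[(1S,2R,6S)-2-(4-methoxy-4-methylpentyl)-2,6-dimethyl-4-(trimethylsilyloxy)cyclohex-3-en-1-yl]propanoate | COC(=O)CC[C@@H]1[C@@](C)(CCCC(C)(C)OC)C=C(O[Si](C)(C)C)C[C@@H]1C
F4 | step 7 | methyl 3-[(1S,2S,4aS,8aR)-2,5,5,8a-tetramethyl-4-oxodecahydronaphthalen-1-yl]propanoate (trans-fused) | COC(=O)CC[C@@H]1[C@@]2(C)CCCC(C)(C)[C@@H]2C(=O)C[C@@H]1C
F5 | step 15 | (5R)-5-[(1R,2E)-1-hydroxy-3-iodobut-2-en-1-yl]-4-methylfuran-2(5H)-one | CC1=CC(=O)O[C@H]1[C@H](O)/C=C(\C)I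
F6 | step 16 | 4-[(1R,2R,4S,4aS,8aS)-2,4-dihydroxy-2,5,5,8a-tetramethyldecahydronaphthalen-1-yl]butan-2-one | CC(=O)CC[C@@H]1[C@@]2(C)CCCC(C)(C)[C@@H]2[C@@H](O)C[C@@]1(C)O
F7 | step 16 | ethyl (2E)-5-[(1R,2R,4S,4aS,8aS)-2,4-dihydroxy-2,5,5,8a-tetramethyldecahydronaphthalen-1-yl]-3-methylpent-2-enoate | CCOC(=O)/C=C(\C)CC[C@@H]1[C@@]2(C)CCCC(C)(C)[C@@H]2[C@@H](O)C[C@@]1(C)O
F8 | step 16 | (2E)-5-[(1R,2R,4S,4aS,8aS)-2,4-dihydroxy-2,5,5,8a-tetramethyldecahydronaphthalen-1-yl]-3-methylpent-2-en-1-ol | OC/C=C(\C)CC[C@@H]1[C@@]2(C)CCCC(C)(C)[C@@H]2[C@@H](O)C[C@@]1(C)O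
F9 | step 16 | (2E)-5-[(1R,2R,4S,4aS,8aS)-2,4-dihydroxy-2,5,5,8a-tetramethyldecahydronaphthalen-1-yl]-3-methylpent-2-enal | O=C/C=C(\C)CC[C@@H]1[C@@]2(C)CCCC(C)(C)[C@@H]2[C@@H](O)C[C@@]1(C)O
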